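The readings come from a simulation on assumed constants; noise was put on by code.

At 2.5 min every flask has had the same time, so what you read is the share of its charge that this time could buy.

| flask | substrate | reagent | free catalyst | remark | time |
|---|---|---|---|---|---|
| Tuesday's | 0.020 M | 0.050 M | 0.10 mM | run made earlier |  |
| Friday's | 0.32 M | 0.050 M | 0.10 mM | run made earlier |  |
| red | 0.20 M | 0.0500 M | 0.10 mM |  | 2.5 min |
| grey | 0.015 M | 0.0500 M | 0.10 mM |  | 2.5 min |
| violet | 0.050 M | 0.0500 M | 0.10 mM |  | 2.5 min |
| green | 0.15 M | 0.0500 M | 0.10 mM |  | 2.5 min |

| run | time / s | product / % | substrate / % |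
|---|---|---|---|
| Tuesday's | 10.0 | 12 | 85 |
| Tuesday's | 25.0 | 33 | 66 |
| Tuesday's | 50.0 | 63 | 34 |
| Tuesday's | 80.0 | 90 | 16 |
| Friday's | 10.0 | 2 | 96 |
| Friday's | 15.0 | 2 | 99 |
| Friday's | 30.0 | 4 | 96 |
| Friday's | 80.0 | 9 | 93 |

(each reading ± 1.5 percentage points)

- the flasks put in order of amount of product, in percent of the substrate charged, best first, at 2.5 min (red / grey / violet / green)
- the amount of product, in percent of the substrate charged of the flask you put first, at 2.5 min
- the amount of product, in percent of the substrate charged of the flask you put last, at 2.5 min

- a reading or a percentage of product counts all its forms, free or not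

Friday's flask held 16.0 times Tuesday's substrate, yet its product per second by 80.0 s was just 1.43 times Tuesday's by 50.0 s. I therefore take Friday's reading as an average pace, taken while the reagent fell by 57.6% of its charge if each substrate takes one reagent, and scale it by charge and time. For red that gives 27.0%. This is the number to carry: the budget, the share of a flask's charge that Friday's pace turns over by the time of reading. Green gets 36.0%, violet 108% and grey 360%, so the order reads grey, violet, green, red.

One number is not enough, though. If each substrate takes one reagent, the reagent is the limiting reagent in red, and its ceiling of 25.0% stands lower than the budget. Green's ceiling is 33.3% and violet's 100%, each also under its budget. I keep the order, expect grey near complete, and expect red under its ceiling, so watch the reagent.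

The forecast says grey > violet > green > red, with 99% first and 24% last, since “the 0.050 M reagent caps product at 0.050 M”.

The flasks give grey > violet > green > red, with 99.9% and 18.4%. Red's 18.4% is 0.681 of its budget and 6.6 percentage points under its ceiling, with 26% of its reagent still unbound at 2.50 min.

    substrate + free catalyst ⇌ catalyst intermediate A (K = 180 /M, k = 13000 /M/s)
    reagent + catalyst intermediate A ⇌ catalyst intermediate B (K = 24.0 /M, k = 450 /M/s)
    catalyst intermediate B → catalyst intermediate C (k = 11.0 /s)
    catalyst intermediate C → free catalyst + product (k = 11.0 /s)
    crystals ⇌ product, rate k5*(cs5 - [product]) while solid is left; crystals form when [product] > cs5 (solubility = 0.790 mM, k = 1.60 /s)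
    2 free catalyst ⇌ resting dimer, settled at all times (K = 3600 /M)

Give red 0.085 M of reagent instead: the budget stays 27.0% and the ceiling rises to 0.425 equiv, so the ceiling now stands above the budget. That flask gives 25.5%, with 40% of its reagent left.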